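**Plan**

- Retrosynthesis: ring A is cut at two bonds, enone C=O carbon to C(Me)= and C(OMe) to CMe2. This takes out 1-methoxyprop-1-yne and leaves a ring B acid chloride whose second acyl arm is an isobutyryl enol silane.
- Enabling feature: ring A is the O-methyl ether of a cyclohexane-1,3,5-trione, formally a mixed trimer of three ketenes. Its C(Me)=C(OMe) unit is one ketene in O-methylated (ynol ether) form, lying between an acyl carbon and the α-carbon of the next ketone.
- Further cuts: quaternary carbon–isobutyryl bond (ester enolate acylation), ring B alkene (ring-closing metathesis), quaternary carbon–CH2 bond (malonate alkylation), CH(iPr)–malonate bond (Michael addition).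
- Forward order: open chain, then ring B, then the quaternary carbon, then ring A last. The homoprenyl group is fixed 1,3 to the future spiro carbon by connectivity, a pattern a myrcene Diels–Alder reaction is not expected to secure.
- Stereochemistry: the CH(iPr) centre comes from the (S)-pyrrolidine catalyst in step 3. The spiro centre comes from acylation anti to isopropyl in step 8, which decides that the acyl arm cis to isopropyl becomes the enone carbonyl.

Key step: step 12

Remark: the malonate carbon in 8, 9, 11 and 12 and C1 of 13 are carried as epimer mixtures, because this carbon is made planar again in step 8.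

**Step 1**
Reactants: 1 2-methylprop-2-en-1-ol, 2 1-bromo-3-methylbut-2-ene
Product: 4 6-methyl-2-methylidenehept-5-en-1-ol, via dilithio dianion of methallyl alcohol 3 (not isolated)
Conditions: n-BuLi (2.2 equiv), TMEDA, Et2O/hexane, 0 °C to rt; then 2, −78 °C to rt
Reagents that add atoms: none
Why: Double deprotonation gives the O,C-dianion, whose allylic carbanion is alkylated by the primary allylic bromide (SN2 dianion alkylation); both termini of the allyl anion give the same constitution.

**Step 2**
Reactants: 4 6-methyl-2-methylidenehept-5-en-1-ol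
Product: 5 2-(bromomethyl)-6-methylhepta-1,5-diene
Conditions: CBr4, PPh3, CH2Cl2, 0 °C
Reagents that add atoms: tetrabromomethane, BrC(Br)(Br)Br
Why: Appel reaction of a primary allylic alcohol; SN2 and SN2' displacement lead to the same 2-substituted allyl bromide.

**Step 3**
Reactants: 6 (E)-4-methylpent-2-enal, 7 tert-butyl methyl malonate
Product: 8 1-tert-butyl 3-methyl 2-[(3S)-2-methyl-5-oxopentan-3-yl]propanedioate
Conditions: (S)-2-[diphenyl(trimethylsilyloxy)methyl]pyrrolidine (10 mol %), AcOH (cat.), EtOH/H2O, 0 °C to rt
Reagents that add atoms: none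
Why: Iminium-activated organocatalytic Michael addition of a malonate to an enal; the diphenyl(silyloxy)methyl group shields one face of the (E)-iminium ion, so the malonate should add to the opposite face of C3 and set the (S) centre that becomes the isopropyl-bearing ring carbon.

**Step 4**
Reactants: 8 1-tert-butyl 3-methyl 2-[(3S)-2-methyl-5-oxopentan-3-yl]propanedioate
Product: 9 1-tert-butyl 3-methyl 2-[(3S)-2-methylhex-5-en-3-yl]propanedioate
Conditions: Ph3PCH3Br (2.5 equiv), KOtBu (2.4 equiv), THF, 0 °C; then 8, −78 °C to rt
Reagents that add atoms: methyltriphenylphosphonium bromide, C[P+](c1ccccc1)(c1ccccc1)c1ccccc1.[Br-]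
Why: Wittig methylenation of the aldehyde; the excess ylide also deprotonates the malonate C–H, which blocks retro-Michael loss of the β-centre, and work-up returns the malonate.

**Step 5**
Reactants: 9 1-tert-butyl 3-methyl 2-[(3S)-2-methylhex-5-en-3-yl]propanedioate, 5 2-(bromomethyl)-6-methylhepta-1,5-diene
Product: 11 1-tert-butyl 3-methyl 2-[(3S)-2-methylhex-5-en-3-yl]-2-(6-methyl-2-methylidenehept-5-en-1-yl)propanedioate, via sodium malonate enolate 10 (not isolated)
Conditions: NaH, DMF/THF, 0 °C; then 5, rt to 50 °C
Reagents that add atoms: none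
Why: Malonate alkylation (SN2) with a reactive allylic bromide builds the fully substituted carbon; its configuration does not matter because one ester is removed in step 7.

**Step 6**
Reactants: 11 1-tert-butyl 3-methyl 2-[(3S)-2-methylhex-5-en-3-yl]-2-(6-methyl-2-methylidenehept-5-en-1-yl)propanedioate
Product: 12 1-tert-butyl 1-methyl (6S)-3-(4-methylpent-3-en-1-yl)-6-(propan-2-yl)cyclohex-3-ene-1,1-dicarboxylate
Conditions: second-generation Grubbs catalyst (5 mol %), CH2Cl2, 40 °C
Reagents that add atoms: none
Why: Ring-closing metathesis between the vinyl group and the 1,1-disubstituted alkene, helped by the geminal diester, should close ring B with the side chain on the alkene carbon 1,3 to the diester carbon; the trisubstituted side-chain alkene is too hindered to compete.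

**Step 7**
Reactants: 12 1-tert-butyl 1-methyl (6S)-3-(4-methylpent-3-en-1-yl)-6-(propan-2-yl)cyclohex-3-ene-1,1-dicarboxylate
Product: 13 tert-butyl (6S)-3-(4-methylpent-3-en-1-yl)-6-(propan-2-yl)cyclohex-3-ene-1-carboxylate
Conditions: LiCl, H2O, DMSO, 150 °C
Reagents that add atoms: none
Why: Krapcho dealkoxycarbonylation, in which chloride attacks the methyl group by SN2 and the carboxylate loses CO2, while the tert-butyl ester cannot be dealkylated this way and should remain.

**Step 8**
Reactants: 13 tert-butyl (6S)-3-(4-methylpent-3-en-1-yl)-6-(propan-2-yl)cyclohex-3-ene-1-carboxylate, 14 2-methylpropanoyl chloride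
Product: 16 tert-butyl (1S,6S)-1-(2-methylpropanoyl)-3-(4-methylpent-3-en-1-yl)-6-(propan-2-yl)cyclohex-3-ene-1-carboxylate, via lithium ester enolate 15 (not isolated)
Conditions: LiN(iPr)2, THF, −78 °C; then 14, −78 to 0 °C
Reagents that add atoms: none
Why: Claisen-type C-acylation of an ester enolate; allylic strain with the exocyclic enolate turns the neighbouring isopropyl group pseudoaxial, so the acid chloride should enter anti to it and place isobutyryl trans and the ester cis to isopropyl at the new quaternary centre.

**Step 9**
Reactants: 16 tert-butyl (1S,6S)-1-(2-methylpropanoyl)-3-(4-methylpent-3-en-1-yl)-6-(propan-2-yl)cyclohex-3-ene-1-carboxylate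
Product: 17 tert-butyldimethylsilyl (1S,6S)-1-[1-(tert-butyldimethylsilyloxy)-2-methylprop-1-en-1-yl]-3-(4-methylpent-3-en-1-yl)-6-(propan-2-yl)cyclohex-3-ene-1-carboxylate
Conditions: TBSOTf (3 equiv), Et3N (4 equiv), CH2Cl2, 0 to 40 °C
Reagents that add atoms: tert-butyldimethylsilyl trifluoromethanesulfonate, CC(C)(C)[Si](C)(C)OS(=O)(=O)C(F)(F)F
Why: The silyl triflate does two known jobs at once, soft enolisation and O-silylation of the ketone at its only α-hydrogen, and exchange of the tert-butyl ester for a silyl ester with loss of isobutene, so no free β-keto acid is ever formed.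

**Step 10**
Reactants: 17 tert-butyldimethylsilyl (1S,6S)-1-[1-(tert-butyldimethylsilyloxy)-2-methylprop-1-en-1-yl]-3-(4-methylpent-3-en-1-yl)-6-(propan-2-yl)cyclohex-3-ene-1-carboxylate
Product: 18 (1S,6S)-1-[1-(tert-butyldimethylsilyloxy)-2-methylprop-1-en-1-yl]-3-(4-methylpent-3-en-1-yl)-6-(propan-2-yl)cyclohex-3-ene-1-carbonyl chloride
Conditions: (COCl)2, DMF (cat.), CH2Cl2, 0 °C to rt; volatiles removed, used crude
Reagents that add atoms: oxalyl chloride, ClC(=O)C(=O)Cl
Why: Conversion of a silyl ester into an acid chloride with oxalyl chloride under chloroiminium catalysis runs without free HCl, which the hindered tetrasubstituted enol silane should tolerate.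

**Step 11**
Reactants: 19 2-chloro-1,1-dimethoxyethane
Product: 21 1-methoxyprop-1-yne, via sodium methoxyacetylide 20 (not isolated)
Conditions: NaNH2 (3 equiv), liquid NH3, −33 °C; then MeI, −33 °C; distillation
Reagents that add atoms: iodomethane, CI
Why: Double elimination (methanol, then HCl) gives the alkoxyacetylide, which is C-methylated by SN2 alkylation in liquid ammonia.

**Step 12**
Reactants: 18 (1S,6S)-1-[1-(tert-butyldimethylsilyloxy)-2-methylprop-1-en-1-yl]-3-(4-methylpent-3-en-1-yl)-6-(propan-2-yl)cyclohex-3-ene-1-carbonyl chloride, 21 1-methoxyprop-1-yne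
Product: 23 (6R,11S)-3-methoxy-2,4,4-trimethyl-8-(4-methylpent-3-en-1-yl)-11-(propan-2-yl)spiro[5.5]undeca-2,8-diene-1,5-dione, via acyl methoxyketenium triflate 22 (not isolated)
Conditions: 21 (3 equiv), TMSOTf (0.2 equiv), 2,6-di-tert-butyl-4-methylpyridine (0.3 equiv), CH2Cl2, −78 to −20 °C
Reagents that add atoms: none
Why: Proposed new method: the silyl triflate turns the acid chloride into an acyl triflate, which acylates the nucleophilic methyl-bearing carbon of the ynol ether (first bond, to the carbon that becomes the enone C=O) and gives ketenium ion 22; its cationic methoxy-bearing carbon is then captured, in the plane of its empty orbital, by the carbon end of the tethered enol silane (second bond, to the CMe2 carbon), and loss of the silyl group as TBSCl returns the silyl triflate. The closest known reaction types are the Friedel–Crafts-type acylation of alkynes by acid chlorides, the trapping of ketenium ions from alkoxy- and siloxyalkynes by π-nucleophiles, and the Mukaiyama addition of silyl enol ethers to oxocarbenium ions; together they amount to a formal [4+2] annulation in which the third ketene of a ketene trimer is supplied as its O-methyl ynol ether. Ring A closes in a 6-endo-dig (enolendo) mode at the digonal ketenium carbon, and the ketenium C=C ends inside the ring as the vinylogous ester. No stereocentre is formed, and the spiro centre keeps its configuration because its two acyl arms were differentiated in step 8 (acid chloride cis, enol silane trans to isopropyl) and each arm can react in one role only. The step needs regioselectivity (OMe next to CMe2), secured by the fixed polarity of the ynol ether, and chemoselectivity for intermolecular acylation of the ynol ether over four-ring self-acylation through the enol silane or acylation of the ring alkene, secured by the much higher nucleophilicity of the ynol ether, used in excess at low temperature with a hindered pyridine buffer.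

**Compound list**

1 | 2-methylprop-2-en-1-ol | C=C(C)CO | starting material
2 | 1-bromo-3-methylbut-2-ene | CC(C)=CCBr | starting material
3 | dilithio dianion of 2-methylprop-2-en-1-ol | [Li]OCC(=C)C[Li] | intermediate
4 | 6-methyl-2-methylidenehept-5-en-1-ol | C=C(CO)CCC=C(C)C | intermediate
5 | 2-(bromomethyl)-6-methylhepta-1,5-diene | C=C(CBr)CCC=C(C)C | intermediate
6 | (E)-4-methylpent-2-enal | CC(C)/C=C/C=O | starting material
7 | tert-butyl methyl malonate | COC(=O)CC(=O)OC(C)(C)C | starting material
8 | 1-tert-butyl 3-methyl 2-[(3S)-2-methyl-5-oxopentan-3-yl]propanedioate | O=CC[C@H](C(C(=O)OC)C(=O)OC(C)(C)C)C(C)C | intermediate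
9 | 1-tert-butyl 3-methyl 2-[(3S)-2-methylhex-5-en-3-yl]propanedioate | C=CC[C@H](C(C(=O)OC)C(=O)OC(C)(C)C)C(C)C | intermediate
10 | sodium enolate of 9 | C=CC[C@H](C(C(=O)OC(C)(C)C)=C([O-])OC)C(C)C.[Na+] | intermediate
11 | 1-tert-butyl 3-methyl 2-[(3S)-2-methylhex-5-en-3-yl]-2-(6-methyl-2-methylidenehept-5-en-1-yl)propanedioate | C=CC[C@H](C(CC(=C)CCC=C(C)C)(C(=O)OC)C(=O)OC(C)(C)C)C(C)C | intermediate
12 | 1-tert-butyl 1-methyl (6S)-3-(4-methylpent-3-en-1-yl)-6-(propan-2-yl)cyclohex-3-ene-1,1-dicarboxylate | COC(=O)C1(C(=O)OC(C)(C)C)CC(CCC=C(C)C)=CC[C@H]1C(C)C | intermediate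
13 | tert-butyl (6S)-3-(4-methylpent-3-en-1-yl)-6-(propan-2-yl)cyclohex-3-ene-1-carboxylate | CC(C)(C)OC(=O)C1CC(CCC=C(C)C)=CC[C@H]1C(C)C | intermediate
14 | 2-methylpropanoyl chloride | CC(C)C(=O)Cl | starting material
15 | lithium enolate of 13 | CC(C)(C)OC([O-])=C1CC(CCC=C(C)C)=CC[C@H]1C(C)C.[Li+] | intermediate
16 | tert-butyl (1S,6S)-1-(2-methylpropanoyl)-3-(4-methylpent-3-en-1-yl)-6-(propan-2-yl)cyclohex-3-ene-1-carboxylate | CC(C)(C)OC(=O)[C@]1(CC(CCC=C(C)C)=CC[C@H]1C(C)C)C(=O)C(C)C | intermediate
17 | tert-butyldimethylsilyl (1S,6S)-1-[1-(tert-butyldimethylsilyloxy)-2-methylprop-1-en-1-yl]-3-(4-methylpent-3-en-1-yl)-6-(propan-2-yl)cyclohex-3-ene-1-carboxylate | CC(C)(C)[Si](C)(C)OC(=O)[C@]1(CC(CCC=C(C)C)=CC[C@H]1C(C)C)C(O[Si](C)(C)C(C)(C)C)=C(C)C | intermediate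
18 | (1S,6S)-1-[1-(tert-butyldimethylsilyloxy)-2-methylprop-1-en-1-yl]-3-(4-methylpent-3-en-1-yl)-6-(propan-2-yl)cyclohex-3-ene-1-carbonyl chloride | ClC(=O)[C@]1(CC(CCC=C(C)C)=CC[C@H]1C(C)C)C(O[Si](C)(C)C(C)(C)C)=C(C)C | intermediate
19 | 2-chloro-1,1-dimethoxyethane | COC(CCl)OC | starting material
20 | sodium methoxyacetylide | [Na+].[C-]#COC | intermediate
21 | 1-methoxyprop-1-yne | CC#COC | intermediate
22 | acyl methoxyketenium triflate from 18 and 21 | C[O+]=C=C(C)C(=O)[C@]1(CC(CCC=C(C)C)=CC[C@H]1C(C)C)C(O[Si](C)(C)C(C)(C)C)=C(C)C.[O-]S(=O)(=O)C(F)(F)F | intermediate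
23 | (6R,11S)-3-methoxy-2,4,4-trimethyl-8-(4-methylpent-3-en-1-yl)-11-(propan-2-yl)spiro[5.5]undeca-2,8-diene-1,5-dione | COC1=C(C)C(=O)[C@]2(CC(CCC=C(C)C)=CC[C@H]2C(C)C)C(=O)C1(C)C | target

**Step count and risks**

Total step count: 12. Longest linear sequence: 9 steps (steps 3, 4, 5, 6, 7, 8, 9, 10 and 12); steps 1 and 2 feed step 5, and step 11 feeds step 12.

Steps most likely to fail:

1. Step 12 (proposed new method). The acyl cation equivalent may be consumed inside the molecule faster than by the ynol ether: four-ring self-acylation through the enol silane would also erase the difference between the two acyl arms, and acylation of the ring alkene is a second drain. The ketenium ion may also lose its O-methyl group to chloride. The fallback uses known chemistry, sets out from 18 and comes back at 23. Acid chloride 18 is C-acylated onto 1,1-dimethoxyprop-1-ene (CC=C(OC)OC; Et3N, CH2Cl2, 0 °C to rt; acylation of a ketene acetal) to give the isolable acyl ketene acetal 1-[(1S,6S)-1-[1-(tert-butyldimethylsilyloxy)-2-methylprop-1-en-1-yl]-3-(4-methylpent-3-en-1-yl)-6-(propan-2-yl)cyclohex-3-en-1-yl]-3,3-dimethoxy-2-methylprop-2-en-1-one F1. The enol silane of F1 is then opened with anhydrous fluoride (tris(dimethylamino)sulfonium difluorotrimethylsilicate, THF, −40 °C to rt). The free enolate should close ring A by conjugate addition to the dimethoxy-bearing carbon and loss of methoxide, which gives 23 with the methoxy group already on the correct carbon.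

2. Step 10. The electron-rich enol silane may be attacked by the chloroiminium catalyst, or may lose its silyl group to adventitious HCl, before the silyl ester has been exchanged. The fallback sets out from 17 and comes back at 18. The much more labile silyl ester of 17 is cleaved alone (KHCO3, THF/H2O, 0 °C) to give potassium (1S,6S)-1-[1-(tert-butyldimethylsilyloxy)-2-methylprop-1-en-1-yl]-3-(4-methylpent-3-en-1-yl)-6-(propan-2-yl)cyclohex-3-ene-1-carboxylate F2. The dried salt is treated with oxalyl chloride in hexane/CH2Cl2 at 0 °C without DMF, so that 18 forms from a carboxylate salt with neither a chloroiminium ion nor HCl present.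

3. Step 8. O-acylation of the crowded, fully substituted ester enolate may compete with C-acylation, and the facial bias may be eroded with a branched acid chloride. The fallback sets out from 13 and comes back at 16. The lithium enolate of 13 (LiN(iPr)2, THF, −78 °C) is added to 2-methylpropanal, a smaller electrophile that can react only at carbon and should again enter anti to isopropyl. This gives tert-butyl (1S,6S)-1-(1-hydroxy-2-methylpropyl)-3-(4-methylpent-3-en-1-yl)-6-(propan-2-yl)cyclohex-3-ene-1-carboxylate F3 as a mixture of carbinol epimers, which is oxidised with Dess–Martin periodinane (NaHCO3, CH2Cl2, rt) to 16.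

**Further compounds**

F1 | step 12 | 1-[(1S,6S)-1-[1-(tert-butyldimethylsilyloxy)-2-methylprop-1-en-1-yl]-3-(4-methylpent-3-en-1-yl)-6-(propan-2-yl)cyclohex-3-en-1-yl]-3,3-dimethoxy-2-methylprop-2-en-1-one | COC(OC)=C(C)C(=O)[C@]1(CC(CCC=C(C)C)=CC[C@H]1C(C)C)C(O[Si](C)(C)C(C)(C)C)=C(C)C
F2 | step 10 | potassium (1S,6S)-1-[1-(tert-butyldimethylsilyloxy)-2-methylprop-1-en-1-yl]-3-(4-methylpent-3-en-1-yl)-6-(propan-2-yl)cyclohex-3-ene-1-carboxylate | [K+].[O-]C(=O)[C@]1(CC(CCC=C(C)C)=CC[C@H]1C(C)C)C(O[Si](C)(C)C(C)(C)C)=C(C)C
F3 | step 8 | tert-butyl (1S,6S)-1-(1-hydroxy-2-methylpropyl)-3-(4-methylpent-3-en-1-yl)-6-(propan-2-yl)cyclohex-3-ene-1-carboxylate | CC(C)(C)OC(=O)[C@]1(CC(CCC=C(C)C)=CC[C@H]1C(C)C)C(O)C(C)C
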